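**Retrosynthetic overview**

1. The route rests on ring B: each prenyl group at C3' and C5' ends in an isopropylidene C2''=C3'' bond, and the two carbons flank O4', the only oxygen whose two ortho positions are exactly C3' and C5'.
2. Both C2''=C3'' bonds are cut by a twofold olefin cross-metathesis, leading back to 7-O-MOM-3',5'-diallylgenistein and 2-methylbut-2-ene; the MOM group at O7 comes off last.
3. The two allyl groups are traced back to O4' by two rounds of O-allylation and aromatic Claisen rearrangement (first to C3', then to C5').
4. O7, the most acidic phenol, is masked first as its MOM ether so that only O4' can carry allyl groups; the 5-OH, hydrogen-bonded to the C4 carbonyl, stays free.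
5. No ring is formed anywhere: rings A, C and B are bought intact as genistein, and the target has no stereocentre.

Key step: step 6

Assumption: the 5-OH, locked in a hydrogen bond to the C4 carbonyl, is taken to be inert to K2CO3 and alkyl halides at or below acetone reflux and is carried unprotected throughout.

**Route**

Step 1
Reactants: 1 genistein; 2 chloromethyl methyl ether
Product: 3 7-O-methoxymethylgenistein
Conditions: MOMCl (1.05 equiv, slow addition), K2CO3 (1.1 equiv), acetone, 0 °C to rt
Reagents that add atoms: chloromethyl methyl ether, COCCl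
Why: Williamson-type O-alkylation in which one equivalent of K2CO3 ionises essentially only the 7-OH (a vinylogous carboxylic acid through the C4 carbonyl), the 5-OH being held in a hydrogen bond to C4=O and the 4'-OH being an ordinary, less acidic phenol, so the MOM group should go on O7.

Step 2
Reactants: 3 7-O-methoxymethylgenistein; 4 allyl bromide
Product: 5 4'-O-allyl-7-O-methoxymethylgenistein
Conditions: allyl bromide (1.3 equiv), K2CO3 (2 equiv), acetone, reflux
Reagents that add atoms: allyl bromide, C=CCBr
Why: Williamson ether synthesis at the only unchelated phenol left (4'-OH), while the hydrogen-bonded 5-OH is not alkylated under these mild conditions and the MOM acetal is stable to base.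

Step 3
Reactants: 5 4'-O-allyl-7-O-methoxymethylgenistein
Product: 7 3'-allyl-7-O-methoxymethylgenistein, via ortho-allyl dienone 6 (not isolated)
Conditions: PhNEt2, 200 °C, sealed tube, Ar
Reagents that add atoms: none
Why: Aromatic Claisen rearrangement, a [3,3]-sigmatropic shift that delivers the allyl group to one of the two equivalent ortho carbons (the para carbon C1' is blocked by ring C) and is followed by enolisation of dienone 6; the basic amine solvent protects the MOM acetal and suppresses acid-induced cyclisation of the ortho-allylphenol.

Step 4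
Reactants: 7 3'-allyl-7-O-methoxymethylgenistein; 4 allyl bromide
Product: 8 4'-O-allyl-3'-allyl-7-O-methoxymethylgenistein
Conditions: allyl bromide (1.5 equiv), K2CO3 (2 equiv), acetone, reflux
Reagents that add atoms: allyl bromide, C=CCBr
Why: Williamson ether synthesis again at the regenerated 4'-OH, which one ortho allyl group does not hinder enough to stop, with the 5-OH still chelated and unreactive.

Step 5
Reactants: 8 4'-O-allyl-3'-allyl-7-O-methoxymethylgenistein
Product: 10 7-O-methoxymethyl-3',5'-diallylgenistein, via diallyl dienone 9 (not isolated)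
Conditions: PhNEt2, 200 °C, sealed tube, Ar
Reagents that add atoms: none
Why: Second aromatic Claisen rearrangement, in which C5' is the only ortho carbon still bearing hydrogen, so the [3,3] shift and enolisation of dienone 9 can end only there (a shift to the substituted C3' is reversible and unproductive because the para position is blocked).

Step 6
Reactants: 10 7-O-methoxymethyl-3',5'-diallylgenistein; 11 2-methylbut-2-ene
Product: 13 7-O-methoxymethyl-3',5'-diprenylgenistein, via monoprenyl monoallyl intermediate 12 (not isolated)
Conditions: second-generation Grubbs catalyst RuCl2(=CHPh)(PCy3)(H2IMes) (10 mol %), 1,4-benzoquinone (10 mol %), 2-methylbut-2-ene/CH2Cl2 (1:1, large excess of the alkene), 40 °C, sealed tube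
Reagents that add atoms: 2-methylbut-2-ene, CC=C(C)C
Why: Olefin cross-metathesis by the Chauvin mechanism: after loss of PCy3 the ruthenium alkylidene adds [2+2] to the unhindered terminal CH=CH2 of an allyl group, cycloreversion and exchange with 2-methylbut-2-ene install the isopropylidene end while propene escapes, and the second allyl group follows the same path through 12. The closest known reaction type is the cross-metathesis of allylarenes, free ortho-allylphenols included, with 2-methylbut-2-ene to give prenylarenes. No ring is closed, and no stereocentre or E/Z element arises because each new C2''=C3'' bond carries two identical methyl groups. The step needs chemoselectivity for the two terminal alkenes over the chromone C2=C3 bond, which is trisubstituted and electron-poor (a vinylogous ester) and should not be engaged, and the meta relationship of the two allyl groups on ring B rules out ring-closing metathesis. Cross- over homo-metathesis is secured by the large excess of 2-methylbut-2-ene used as co-solvent, and allyl-to-propenyl migration by ruthenium hydrides is held back by the 1,4-benzoquinone additive.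

Step 7
Reactants: 13 7-O-methoxymethyl-3',5'-diprenylgenistein
Product: 14 3',5'-diprenylgenistein
Conditions: 3 M aq HCl, MeOH, 50 °C, stopped at full conversion; NaHCO3 quench
Reagents that add atoms: none
Why: Acid-catalysed solvolysis of the MOM acetal (transacetalisation to dimethoxymethane), fast because the 7-phenol is a good leaving group, under dilute acid that the two trisubstituted alkenes and the isoflavone core should survive for the short time needed.

**Compound list**

1 | genistein (5,7,4'-trihydroxyisoflavone) | O=c1c(-c2ccc(O)cc2)coc2cc(O)cc(O)c12 | starting material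
2 | chloromethyl methyl ether (MOMCl) | COCCl | starting material
3 | 7-O-methoxymethylgenistein | COCOc1cc(O)c2c(c1)occ(-c1ccc(O)cc1)c2=O | intermediate
4 | allyl bromide | C=CCBr | starting material
5 | 4'-O-allyl-7-O-methoxymethylgenistein | COCOc1cc(O)c2c(c1)occ(-c1ccc(OCC=C)cc1)c2=O | intermediate
6 | ortho-allyl dienone, 3-(3-allyl-4-oxocyclohexa-1,5-dien-1-yl)-5-hydroxy-7-(methoxymethoxy)chromen-4-one (racemic at the allyl-bearing carbon, not isolated) | COCOc1cc(O)c2c(c1)occ(C1=CC(CC=C)C(=O)C=C1)c2=O | intermediate
7 | 3'-allyl-7-O-methoxymethylgenistein | COCOc1cc(O)c2c(c1)occ(-c1ccc(O)c(CC=C)c1)c2=O | intermediate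
8 | 4'-O-allyl-3'-allyl-7-O-methoxymethylgenistein | COCOc1cc(O)c2c(c1)occ(-c1ccc(OCC=C)c(CC=C)c1)c2=O | intermediate
9 | diallyl dienone, 3-(3,5-diallyl-4-oxocyclohexa-1,5-dien-1-yl)-5-hydroxy-7-(methoxymethoxy)chromen-4-one (sp3 carbon at ring position 3, racemic, not isolated) | COCOc1cc(O)c2c(c1)occ(C1=CC(CC=C)C(=O)C(CC=C)=C1)c2=O | intermediate
10 | 7-O-methoxymethyl-3',5'-diallylgenistein | COCOc1cc(O)c2c(c1)occ(-c1cc(CC=C)c(O)c(CC=C)c1)c2=O | intermediate
11 | 2-methylbut-2-ene | CC=C(C)C | starting material
12 | 3'-allyl-5'-prenyl-7-O-methoxymethylgenistein (monoprenyl monoallyl intermediate, not isolated) | COCOc1cc(O)c2c(c1)occ(-c1cc(CC=C)c(O)c(CC=C(C)C)c1)c2=O | intermediate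
13 | 7-O-methoxymethyl-3',5'-diprenylgenistein | COCOc1cc(O)c2c(c1)occ(-c1cc(CC=C(C)C)c(O)c(CC=C(C)C)c1)c2=O | intermediate
14 | 3',5'-diprenylgenistein | CC(C)=CCc1cc(-c2coc3cc(O)cc(O)c3c2=O)cc(CC=C(C)C)c1O | target

**Step count**

Total steps: 7. Longest linear sequence: 7 steps (1 to 14).

**Steps most likely to fail**

Step 6 (twofold cross-metathesis). The catalyst may die before the second allyl group has exchanged. Ruthenium hydrides may shift the allyl double bonds into conjugation with ring B. The ethylidene end of 2-methylbut-2-ene may be transferred in place of the isopropylidene end, giving but-2-enyl congeners that are hard to separate. The fallback sets out from 3 and comes back to the route at 13, and puts the prenyl groups on by the reverse-prenyl ether Claisen sequence.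
- Compound 3 is O-alkylated at O4' with 3-chloro-3-methylbut-1-yne (K2CO3, KI, CuI cat., acetone, reflux) to give 4'-O-(1,1-dimethylprop-2-ynyl)-7-O-methoxymethylgenistein F1.
- Semihydrogenation (H2, Pd on CaCO3 poisoned with Pb(OAc)2, quinoline, EtOAc) should give 4'-O-(1,1-dimethylallyl)-7-O-methoxymethylgenistein F2.
- Heating in PhNEt2 at about 130 °C should bring about the aromatic Claisen rearrangement through the ortho-prenyl dienone F3 (not isolated) to 3'-prenyl-7-O-methoxymethylgenistein F4.
- The same three operations on F4 lead through 4'-O-(1,1-dimethylprop-2-ynyl)-3'-prenyl-7-O-methoxymethylgenistein F5, 4'-O-(1,1-dimethylallyl)-3'-prenyl-7-O-methoxymethylgenistein F6 and the diprenyl dienone F7 (not isolated) to 13, which enters step 7.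

Step 7 (MOM cleavage). While the acetal is being cleaved, the acid may close a prenyl group onto O4' to form a 2,2-dimethylchroman, or HCl or methanol may add across the trisubstituted alkenes. The fallback sets out from 10 and comes back at 14, and reverses the order of deprotection and metathesis.
- Compound 10 is treated with 3 M aq HCl in MeOH at 50 °C, conditions under which terminal allyl groups should neither cyclise nor add HCl, to give 3',5'-diallylgenistein F8.
- Twofold cross-metathesis of F8 with 2-methylbut-2-ene 11 (second-generation Grubbs catalyst RuCl2(=CHPh)(PCy3)(H2IMes), 1,4-benzoquinone, 2-methylbut-2-ene/THF, 40 °C) should pass through 3'-allyl-5'-prenylgenistein F9 (not isolated) and end directly at 14, so that no acid ever meets a prenyl group.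

Step 1 (site-selective MOM protection). Discrimination between O7 and O4' may be poor, giving double alkylation or a mixture of mono-ethers that lowers throughput at the very start. The fallback sets out from 1 and comes back at 3, and fixes the site through ester chemistry.
- Genistein 1 is peracetylated (Ac2O, pyridine) to 5,7,4'-tri-O-acetylgenistein F10.
- Thiophenol and imidazole in NMP should remove only the 7-O-acetyl group, the ester of the most acidic phenol, to give 5,4'-di-O-acetylgenistein F11.
- MOMCl and i-Pr2NEt in CH2Cl2 alkylate the single free phenol to give 5,4'-di-O-acetyl-7-O-methoxymethylgenistein F12.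
- K2CO3 in MeOH strips both acetates and delivers 3.

**Further compounds**

F1 | step 6 | 4'-O-(1,1-dimethylprop-2-ynyl)-7-O-methoxymethylgenistein | COCOc1cc(O)c2c(c1)occ(-c1ccc(OC(C)(C)C#C)cc1)c2=O
F2 | step 6 | 4'-O-(1,1-dimethylallyl)-7-O-methoxymethylgenistein | COCOc1cc(O)c2c(c1)occ(-c1ccc(OC(C)(C)C=C)cc1)c2=O
F3 | step 6 | ortho-prenyl dienone (not isolated, racemic at the prenyl-bearing carbon) | COCOc1cc(O)c2c(c1)occ(C1=CC(CC=C(C)C)C(=O)C=C1)c2=O
F4 | step 6 | 3'-prenyl-7-O-methoxymethylgenistein | COCOc1cc(O)c2c(c1)occ(-c1ccc(O)c(CC=C(C)C)c1)c2=O
F5 | step 6 | 4'-O-(1,1-dimethylprop-2-ynyl)-3'-prenyl-7-O-methoxymethylgenistein | COCOc1cc(O)c2c(c1)occ(-c1ccc(OC(C)(C)C#C)c(CC=C(C)C)c1)c2=O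
F6 | step 6 | 4'-O-(1,1-dimethylallyl)-3'-prenyl-7-O-methoxymethylgenistein | COCOc1cc(O)c2c(c1)occ(-c1ccc(OC(C)(C)C=C)c(CC=C(C)C)c1)c2=O
F7 | step 6 | diprenyl dienone (not isolated, racemic at the sp3 ring carbon) | COCOc1cc(O)c2c(c1)occ(C1=CC(CC=C(C)C)C(=O)C(CC=C(C)C)=C1)c2=O
F8 | step 7 | 3',5'-diallylgenistein | C=CCc1cc(-c2coc3cc(O)cc(O)c3c2=O)cc(CC=C)c1O
F9 | step 7 | 3'-allyl-5'-prenylgenistein (not isolated) | C=CCc1cc(-c2coc3cc(O)cc(O)c3c2=O)cc(CC=C(C)C)c1O
F10 | step 1 | 5,7,4'-tri-O-acetylgenistein | CC(=O)Oc1ccc(cc1)-c1coc2cc(OC(C)=O)cc(OC(C)=O)c2c1=O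
F11 | step 1 | 5,4'-di-O-acetylgenistein | CC(=O)Oc1ccc(cc1)-c1coc2cc(O)cc(OC(C)=O)c2c1=O
F12 | step 1 | 5,4'-di-O-acetyl-7-O-methoxymethylgenistein | COCOc1cc(OC(C)=O)c2c(c1)occ(-c1ccc(OC(C)=O)cc1)c2=O
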